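## The problem

The target is a B-type procyanidin trimer: an upper epicatechin 3-O-gallate (unit T) is bonded through C4 to C6 of a middle epicatechin 3-O-gallate (unit M), whose C4 is bonded to C8 of a lower (+)-catechin. It holds eight stereocentres: C2, C3 and C4 of units T and M (each 2R,3R with the C4 aryl group β, trans to O3 and to the C2 aryl) and C2 and C3 of catechin (2R,3S). It also carries two diarylmethine interflavan bonds of unlike regiochemistry, two galloyl esters on two of three secondary hydroxyls, and eighteen phenols. A flavan C4 cation attacks a phloroglucinol-type ring at C8, so the 4→8 bond can come from a cationic coupling; the 4→6 bond between T and M cannot, and C6 of unit M has to be addressed on purpose. Units M and catechin can be taken from the chiral pool, and in unit M the C3 oxygen steers a C4 substituent trans. C4 of unit T sits on an aromatic carbon four bonds from the nearest stereocentre and needs outside control; once set, it can steer O3 trans, and O3 can steer the C2 aryl cis. The free polyphenol is oxidised in basic aerobic media, the interflavan bonds are cleaved by strong acid, and the gallates are lost to base and nucleophiles, so phenols travel as benzyl ethers, the hydroxyls to be galloylated as silyl ethers, and the esters go on just before a neutral hydrogenolysis. The enabling feature is ring C of unit T: with O1 removed between C8a and C2, atoms C2, C3, C4, C4a and C8a form the five-membered ring of a 3-arylindan-1-one whose C3 is the diarylmethine C4 and whose carbonyl carbon is C2, so oxygen insertion with aryl migration restores the pyran ring.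

## Retrosynthesis

**End game.** In target 31 the O–benzyl bonds and one C8–Br bond are cut first, leading to the fully benzylated bromo trimer 30; one neutral hydrogenolysis should remove nineteen benzyl groups and the bromine. The two ester C–O bonds of 30 are cut next, to diol 28 and acid 29. Galloylation is placed last because aryl esters would not survive the organometallic, enolate and fluoride steps before it; O3 of catechin is told apart from the other two by its benzyl ether. Diol 28 comes from the bis-silyl ether 27.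

**Ring B of unit T.** In 27 the C2–H bond and the C2–aryl bond of unit T are cut, leading through lactol 26 to silyloxy lactone 22 and aryl bromide 23. Compared with carrying ring B from the start, this keeps the chain short and puts C2 under control of the neighbouring O3 in the last carbon–carbon bond formation. The forward steps must give a single addition to an aryl ester and a hydride delivery that places the C2 aryl cis to O3.

**O3 of unit T.** The C3–O bond of 22 is cut, to hydroxy lactone 21 and then to lactone 19. An enolate oxidation is asked to enter trans to the C4 aryl group; 19 is simpler by one stereocentre and one protecting group.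

**Key disconnection.** In lactone 19 the C8a–O1 bond is cut and C8a is reconnected to the carbonyl carbon, giving indanone 17. The lactone could instead be cut at C4–C4a (acid-mediated hydroarylation of a cinnamate, with no control of C4) or at C4–C6 of unit M (conjugate addition of a doubly ortho-substituted aryl metal to a coumarin, badly hindered). The oxygen-insertion cut moves the stereochemical problem to a carbocycle for which a catalytic asymmetric ring closure exists. The forward reaction must migrate the aryl carbon, not the methylene group, and must spare the benzyloxyarenes.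

**The indanone ring.** In 17 the acyl–CH2 bond and the C3–H bond are cut, giving the 2-(1-arylvinyl)benzaldehyde 16, which has no stereocentre in unit T. A rhodium-catalysed hydroacylation has to set C3 under ligand control.

**The 1,1-diarylethene.** The vinyl–aryl bond of 16 is cut to vinyl boronate 13 and iodoaldehyde 15, the latter from aldehyde 14. Boron is placed on the M side because a 1-borylvinyl group grows from an alkyne. Iodide is chosen on the small partner so that the C8 bromine of unit M is not touched by zerovalent palladium.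

**Boron and the alkyne carbon.** The C–B bond of 13 is cut to alkyne 12, and the terminal alkyne carbon of 12 is cut to aldehyde 11. The formyl group is thus the anchor for everything built on C6.

**The 4→8 bond.** The C4(M)–C8(catechin) bond of 11 is cut to the C4 ether 7 and penta-O-benzylcatechin 10 (from 9, from catechin 8). This bond must be made before C4 of unit T exists, since a diarylmethine there would not survive the C4 oxidation that prepares 7. The ring A of 7 is fully substituted, so self-condensation is excluded.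

**Unit M.** Ether 7 is traced to aldehyde 6 (C4–O bond), 6 to silyl ether 4 (C6–CHO bond), and 4 through bromide 3 and tetrabenzyl ether 2 to (−)-epicatechin 1. The C8 bromine serves twice: it sends the formyl group to C6 and it blocks C8 in the coupling.

## Roads not taken

Alternative 1: Ring A of unit M is cut at C4a–C8a, C5–C6 and C8–C8a and assembled on C4 of a finished unit T. In the forward sense, heating cyclobutenone A1 with siloxyalkyne A2 should open the four-membered ring to a vinylketene, which adds to the alkyne; a second ring opening and a six-electron closure then give phenol A3.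
- Merits: the 4→6 pattern is written by construction, so no blocking bromine is needed. The three oxygens of the new ring come out differentiated. Unit T keeps the stereocentres of natural epicatechin.
- Weak points: after A3, ring C of unit M with C2, C3 and the C4 link to catechin must be built from the acetal carbon next to a sensitive flavan, which is the hard part of a flavan-3-ol synthesis done from scratch. A1 has no short source. The benzannulation needs prolonged heating of a C4-substituted flavan.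
- Comparison: this road is better in regiocontrol and in doing without bromine. The chosen plan sets against it an intact epicatechin as unit M, an established 4→8 coupling, and only the three stereocentres of ring C of unit T to create.

Alternative 2: The C4–C4a bond of unit M is cut. In the forward sense BF3·OEt2 opens trans-epoxide A4 at the carbon bearing catechin C8, and an ortho carbon of the aryl ether attacks with inversion (6-endo) to give A5.
- Merits: the aryl ether of A4 is symmetric about the O1–C6 axis, so both ortho carbons lead to the same product. O3 of unit M emerges free and distinct, and the gallate of unit T is already in place, so the end game from A5 is shorter than from 27. Units T and catechin both come from the chiral pool.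
- Weak points: A4 needs a stereodefined benzylic aryl ether at C2 next to an epoxide whose C4 carries the electron-rich catechin ring. Such an epoxide ionises easily, so stereospecific opening, freedom from hydride-shift rearrangement and 6-endo over 5-exo closure are all uncertain. C2 and C3 of unit M must be made by asymmetric synthesis.
- Comparison: this road is better in convergence and in end-game economy, and it avoids a peracid. The chosen plan sets against it that C2, C3 and C4 of unit M are bought from epicatechin and that no acid-labile benzylic epoxide is carried.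

Alternative 3: The C3–C4 bond of ring C of unit T is cut. In the forward sense acid ionises the bis-aryl carbinol A6, the enol gallate carbon attacks the cation (6-endo), and Et3SiH reduces the C2 oxocarbenium ion to give A7.
- Merits: this is the shortest road. A6 could be reached from aldehyde 11 by an aryl-metal addition, the gallate arrives in place, and ring C with three stereocentres forms in one operation.
- Weak points: only the remote stereocentres of unit M control C4 of unit T, and the guidance of the hydride by the gallate is conjecture. Et3SiH can reduce the doubly benzylic cation directly before the weakly nucleophilic enol ester closes the ring.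
- Comparison: this road is clearly better in step count, by several steps. The chosen plan sets against it ligand control of C4 and two well-understood substrate-controlled steps for C3 and C2.

Key step: step 14

## Route

Assumption: 14, 23 and 29 are taken as purchased; the sense of induction in step 13 is taken to be ligand-controlled, (S)-BINAP being written for the (3R)-indanone 17 and the antipodal ligand being used should the sense prove opposite.

Abbreviations: TBS = tert-butyldimethylsilyl; "D-6-yl" = the residue of 11 without its formyl group, bonded through C6 of unit M, i.e. 8-bromo-5,7,3',4'-tetra-O-benzyl-3-O-TBS-epicatechin-(4β→8)-(3,5,7,3',4'-penta-O-benzylcatechin).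

Step 1
Reactants: 1 (−)-epicatechin
Product: 2 5,7,3',4'-tetra-O-benzyl-(−)-epicatechin (2R,3R)
Conditions: BnBr (4.4 equiv), K2CO3, DMF, 0 °C → rt
Reagents that add atoms: benzyl bromide, BrCc1ccccc1
Why: Williamson ether synthesis; the weak base alkylates the four phenols and leaves the secondary 3-OH free, and the mild temperature avoids C2 epimerisation.

Step 2
Reactants: 2 5,7,3',4'-tetra-O-benzyl-(−)-epicatechin
Product: 3 8-bromo-5,7,3',4'-tetra-O-benzyl-(−)-epicatechin
Conditions: NBS (1.0 equiv), CH2Cl2, −78 °C → rt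
Reagents that add atoms: N-bromosuccinimide, O=C1CCC(=O)N1Br
Why: Electrophilic aromatic bromination; C8 is the more nucleophilic of the two free ring-A positions, and one equivalent at low temperature should stop at the monobromide.

Step 3
Reactants: 3 8-bromo-5,7,3',4'-tetra-O-benzyl-(−)-epicatechin
Product: 4 8-bromo-5,7,3',4'-tetra-O-benzyl-3-O-TBS-(−)-epicatechin
Conditions: TBSOTf, 2,6-lutidine, CH2Cl2, 0 °C
Reagents that add atoms: tert-butyldimethylsilyl triflate, CC(C)(C)[Si](C)(C)OS(=O)(=O)C(F)(F)F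
Why: Silylation of a hindered axial secondary alcohol with a silyl triflate; the TBS ether is orthogonal to benzyl and marks O3 of unit M for later galloylation.

Step 4
Reactants: 4 8-bromo-5,7,3',4'-tetra-O-benzyl-3-O-TBS-(−)-epicatechin
Product: 6 8-bromo-6-formyl-5,7,3',4'-tetra-O-benzyl-3-O-TBS-(−)-epicatechin, via C6 iminium chloride 5 (not isolated)
Conditions: POCl3, DMF, 0 → 50 °C; then aq NaOAc
Reagents that add atoms: N,N-dimethylformamide, CN(C)C=O
Why: Vilsmeier–Haack formylation; C6 is the only free position of the trioxygenated ring A and the catechol ether ring B is far less reactive. Buffered hydrolysis of iminium salt 5 should spare the silyl ether.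

Step 5
Reactants: 6 8-bromo-6-formyl-5,7,3',4'-tetra-O-benzyl-3-O-TBS-(−)-epicatechin
Product: 7 4β-(2-ethoxyethoxy) derivative of 6 (C4 alkoxy group trans to O3)
Conditions: DDQ (2 equiv), 2-ethoxyethanol (5 equiv), CH2Cl2, rt
Reagents that add atoms: 2-ethoxyethanol, CCOCCO
Why: DDQ benzylic oxidation by hydride abstraction at C4; the alcohol traps the cation on the face opposite the 3-silyloxy and 2-aryl groups, giving the 4β ether. The 2-ethoxyethoxy group is a chelating leaving group for step 8.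

Step 6
Reactants: 8 (+)-catechin
Product: 9 5,7,3',4'-tetra-O-benzyl-(+)-catechin (2R,3S)
Conditions: BnBr (4.4 equiv), K2CO3, DMF, 0 °C → rt
Reagents that add atoms: benzyl bromide, BrCc1ccccc1
Why: Williamson ether synthesis, as in step 1.

Step 7
Reactants: 9 5,7,3',4'-tetra-O-benzyl-(+)-catechin
Product: 10 3,5,7,3',4'-penta-O-benzyl-(+)-catechin
Conditions: NaH, BnBr, Bu4NI (cat.), THF, 0 °C → rt
Reagents that add atoms: benzyl bromide, BrCc1ccccc1
Why: Williamson etherification of the secondary alkoxide; the 3-O-benzyl group keeps this hydroxyl out of the galloylation and leaves in the final hydrogenolysis.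

Step 8
Reactants: 7 4β-(2-ethoxyethoxy) electrophile; 10 3,5,7,3',4'-penta-O-benzyl-(+)-catechin (1.5 equiv)
Product: 11 D-6-carbaldehyde: 8-bromo-6-formyl-5,7,3',4'-tetra-O-benzyl-3-O-TBS-epicatechin-(4β→8)-(penta-O-benzylcatechin)
Conditions: TMSOTf (0.2 equiv), CH2Cl2, −78 → −40 °C; Et3N quench
Reagents that add atoms: none
Why: Lewis-acid-promoted flavan C4 arylation (Friedel–Crafts type); C8 of 10 attacks the C4 cation anti to the 3-silyloxy and 2-aryl groups, setting C4 of unit M β (3,4-trans). Ring A of 7 is fully substituted, so it cannot self-condense, and the hindered, donor-flanked aldehyde should stay inert.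

Step 9
Reactants: 11 D-6-carbaldehyde
Product: 12 6-ethynyl dimer (D-6-yl acetylene)
Conditions: dimethyl (1-diazo-2-oxopropyl)phosphonate, K2CO3, MeOH/THF, rt
Reagents that add atoms: Ohira–Bestmann reagent, COP(=O)(OC)C(=[N+]=[N-])C(C)=O
Why: Ohira–Bestmann variant of the Seyferth–Gilbert homologation; carbonate in methanol tolerates the silyl ether, the aryl bromide and the benzyl ethers.

Step 10
Reactants: 12 6-ethynyl dimer
Product: 13 6-[1-(pinacolboryl)vinyl] dimer (D-6-yl at the boron-bearing vinyl carbon)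
Conditions: B2pin2 (1.1 equiv), (SIMes)CuCl (5 mol %), NaOt-Bu (10 mol %), MeOH (2 equiv), THF, −15 °C → rt
Reagents that add atoms: bis(pinacolato)diboron, CC1(C)OB(OC1(C)C)B1OC(C)(C)C(C)(C)O1
Why: Copper-catalysed protoboration of a terminal alkyne; with the N-aryl carbene ligand (SIMes = 1,3-dimesitylimidazolin-2-ylidene) the Cu–B bond should add with boron on the internal carbon, and methanol cleaves the vinyl–copper bond.

Step 11
Reactants: 14 3,5-bis(benzyloxy)benzaldehyde
Product: 15 2-iodo-3,5-bis(benzyloxy)benzaldehyde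
Conditions: NIS (1.05 equiv), TFA (cat.), MeCN, rt
Reagents that add atoms: N-iodosuccinimide, O=C1CCC(=O)N1I
Why: Electrophilic aromatic iodination; C2 is ortho to one benzyloxy group and para to the other, and is the position halogenated in 3,5-dialkoxybenzaldehydes.

Step 12
Reactants: 13 6-[1-(pinacolboryl)vinyl] dimer; 15 2-iodo-3,5-bis(benzyloxy)benzaldehyde
Product: 16 2-[1-(D-6-yl)vinyl]-3,5-bis(benzyloxy)benzaldehyde
Conditions: Pd(dppf)Cl2 (5 mol %), K3PO4, 1,4-dioxane/H2O, 60 °C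
Reagents that add atoms: none
Why: Suzuki–Miyaura coupling; the C–I bond of 15, activated by the ortho formyl group, should undergo oxidative addition far faster than the electron-rich, doubly ortho-oxygenated C8–Br bond, so the blocking bromine stays.

Step 13
Reactants: 16 2-[1-(D-6-yl)vinyl]-3,5-bis(benzyloxy)benzaldehyde
Product: 17 (3R)-4,6-bis(benzyloxy)-3-(D-6-yl)indan-1-one
Conditions: [Rh(cod)Cl]2 (5 mol %), (S)-BINAP (11 mol %), AgBF4 (10 mol %), CH2Cl2, rt
Reagents that add atoms: none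
Why: Intramolecular rhodium-catalysed alkene hydroacylation of a 2-(1-substituted vinyl)benzaldehyde; the acyl rhodium hydride transfers hydride to the internal alkene carbon and acyl–CH2 reductive elimination closes the ring. C3 is set in the hydride transfer by the BINAP ligand, the nearest substrate stereocentre being four bonds away.

Step 14
Reactants: 17 (3R)-4,6-bis(benzyloxy)-3-(D-6-yl)indan-1-one
Product: 19 (4R)-5,7-bis(benzyloxy)-4-(D-6-yl)-3,4-dihydrocoumarin, via Criegee adduct 18 (not isolated)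
Conditions: mCPBA (1.5 equiv), Sc(OTf)3 (10 mol %), CH2Cl2, −20 → 0 °C
Reagents that add atoms: m-chloroperbenzoic acid, OOC(=O)c1cccc(Cl)c1
Why: Sc(OTf)3 activates the indanone carbonyl and the peracid adds to give Criegee adduct 18. In 18 the C1–C7a bond lies anti-periplanar to the O–O bond, and the aryl carbon C7a shifts from carbon to oxygen as m-chlorobenzoate leaves, forming the C8a–O1 bond of unit T. The closest known reaction type is the Baeyer–Villiger oxidation of indan-1-ones to 3,4-dihydrocoumarins. The six-membered lactone is not closed end to end but arises by enlargement of the five-membered ketone ring through this 1,2-shift. No stereocentre is made: the bonds at C3 of 17 are untouched, so it becomes C4 of 19 unchanged. The step needs aryl over methylene migration; an sp2 carbon that can bridge in the transition state should outrun a primary alkyl group, although both benzyloxy groups are meta to C7a and lend no resonance help. It also needs the ketone to be oxidised before the benzyloxyarenes; low temperature, carbonyl-directed Lewis acid activation, the bromine on ring A of unit M and the absence of free phenols are relied on for that.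

Step 15
Reactants: 19 (4R)-5,7-bis(benzyloxy)-4-(D-6-yl)-3,4-dihydrocoumarin
Product: 21 (3R,4R)-3-hydroxy lactone (3,4-trans), via potassium enolate 20 (not isolated)
Conditions: KN(SiMe3)2 (1.2 equiv), THF, −78 °C; 2-(phenylsulfonyl)-3-phenyloxaziridine, −78 °C; AcOH
Reagents that add atoms: 2-(phenylsulfonyl)-3-phenyloxaziridine, O=S(=O)(c1ccccc1)N1OC1c1ccccc1
Why: Enolate hydroxylation with an N-sulfonyloxaziridine (Davis oxidation); enolate 20 should be attacked on the face opposite the pseudo-axial C4 aryl group, setting C3 trans to C4. At −78 °C the aryl ester enolate should not fragment to a ketene.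

Step 16
Reactants: 21 (3R,4R)-3-hydroxy lactone
Product: 22 (3R,4R)-3-(TBS-oxy)-5,7-bis(benzyloxy)-4-(D-6-yl)-3,4-dihydrocoumarin
Conditions: TBSOTf, 2,6-lutidine, CH2Cl2, −40 → 0 °C
Reagents that add atoms: tert-butyldimethylsilyl triflate, CC(C)(C)[Si](C)(C)OS(=O)(=O)C(F)(F)F
Why: Silyl triflate silylation of a hindered α-hydroxy lactone; the ether protects O3 in step 17 and gives the bulk that steers the hydride in step 18.

Step 17
Reactants: 22 3-(TBS-oxy) lactone; 23 4-bromo-1,2-bis(benzyloxy)benzene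
Product: 26 lactol: 2-hydroxy-2-[3,4-bis(benzyloxy)phenyl]-3-(TBS-oxy)-5,7-bis(benzyloxy)-4-(D-6-yl)chroman (C2 anomers in equilibrium with the ring-opened hydroxy ketone), via 3,4-bis(benzyloxy)phenyllithium 24 (not isolated), via 3,4-bis(benzyloxy)phenylcerium dichloride 25 (not isolated)
Conditions: 23, n-BuLi, THF, −78 °C; CeCl3, −78 °C; then 22, −78 °C; aq NH4Cl
Reagents that add atoms: none
Why: Organocerium addition to a lactone; the weakly basic, oxophilic reagent 25 should add once to the aryl ester carbonyl without enolising the α-silyloxy lactone or exchanging with the C8 bromide. The crowded adduct should resist a second addition.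

Step 18
Reactants: 26 lactol
Product: 27 bis-silyl trimer
Conditions: Et3SiH (5 equiv), TMSOTf (0.2 equiv), CH2Cl2, −78 → −40 °C
Reagents that add atoms: none
Why: Ionic reduction of a lactol through the cyclic oxocarbenium ion, as in C-aryl glycoside synthesis. Allylic strain with the C2 aryl and peri strain with the C5 benzyloxy group should hold O3 and the C4 aryl pseudo-axial; axial hydride delivery anti to the C3–O bond then leaves the C2 aryl equatorial and cis to O3 (2R). Silyl and benzyl ethers and both interflavan bonds should tolerate catalytic silyl triflate at this temperature.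

Step 19
Reactants: 27 bis-silyl trimer
Product: 28 diol: the trimer of 27 with free 3-OH on units T and M
Conditions: Bu4NF (4 equiv), AcOH (4 equiv), THF, rt → 40 °C
Reagents that add atoms: none
Why: Fluoride desilylation; both secondary TBS ethers are cleaved while benzyl ethers, the aryl bromide and the interflavan bonds stay.

Step 20
Reactants: 28 diol; 29 3,4,5-tris(benzyloxy)benzoic acid (4 equiv)
Product: 30 fully benzylated 8-bromo trimer 3,3'-di-O-(3,4,5-tri-O-benzylgalloyl) ester (gallates on O3 of units T and M)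
Conditions: DCC (4 equiv), DMAP (2 equiv), CH2Cl2, rt → 35 °C
Reagents that add atoms: none
Why: Steglich esterification; the two axial 3-hydroxyls are hindered but are the only free hydroxyls, O3 of catechin being benzylated.

Step 21
Reactants: 30 fully benzylated 8-bromo trimer digallate
Product: 31 target
Conditions: H2 (1 atm), Pd(OH)2/C, NaOAc (1.2 equiv), THF/MeOH/H2O, rt
Reagents that add atoms: none
Why: Catalytic hydrogenolysis of nineteen benzyl ethers with hydrodebromination at C8 of unit M; acetate buffers the hydrogen bromide so that the interflavan bonds and gallates meet neither strong acid nor base.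

## Compound list

1 | (−)-epicatechin, (2R,3R)-2-(3,4-dihydroxyphenyl)chroman-3,5,7-triol | O[C@@H]1Cc2c(O)cc(O)cc2O[C@@H]1c1ccc(O)c(O)c1 | starting material
2 | 5,7,3',4'-tetra-O-benzyl-(−)-epicatechin (2R,3R) | O[C@@H]1Cc2c(OCc5ccccc5)cc(OCc5ccccc5)cc2O[C@@H]1c1ccc(OCc5ccccc5)c(OCc5ccccc5)c1 | intermediate
3 | 8-bromo-5,7,3',4'-tetra-O-benzyl-(−)-epicatechin (2R,3R) | O[C@@H]1Cc2c(OCc5ccccc5)cc(OCc5ccccc5)c(Br)c2O[C@@H]1c1ccc(OCc5ccccc5)c(OCc5ccccc5)c1 | intermediate
4 | 8-bromo-5,7,3',4'-tetra-O-benzyl-3-O-TBS-(−)-epicatechin (2R,3R) | CC(C)(C)[Si](C)(C)O[C@@H]1Cc2c(OCc5ccccc5)cc(OCc5ccccc5)c(Br)c2O[C@@H]1c1ccc(OCc5ccccc5)c(OCc5ccccc5)c1 | intermediate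
5 | C6 N,N-dimethyliminium chloride of 4 (Vilsmeier adduct, not isolated) | CC(C)(C)[Si](C)(C)O[C@@H]1Cc2c(OCc5ccccc5)c(C=[N+](C)C)c(OCc5ccccc5)c(Br)c2O[C@@H]1c1ccc(OCc5ccccc5)c(OCc5ccccc5)c1.[Cl-] | intermediate
6 | 8-bromo-6-formyl-5,7,3',4'-tetra-O-benzyl-3-O-TBS-(−)-epicatechin (2R,3R) | CC(C)(C)[Si](C)(C)O[C@@H]1Cc2c(OCc5ccccc5)c(C=O)c(OCc5ccccc5)c(Br)c2O[C@@H]1c1ccc(OCc5ccccc5)c(OCc5ccccc5)c1 | intermediate
7 | 4β-(2-ethoxyethoxy)-8-bromo-6-formyl-5,7,3',4'-tetra-O-benzyl-3-O-TBS-epicatechin (2R,3R; C4 alkoxy trans to O3) | CC(C)(C)[Si](C)(C)O[C@@H]1[C@@H](OCCOCC)c2c(OCc5ccccc5)c(C=O)c(OCc5ccccc5)c(Br)c2O[C@@H]1c1ccc(OCc5ccccc5)c(OCc5ccccc5)c1 | intermediate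
8 | (+)-catechin (2R,3S) | Oc1cc(O)c2c(c1)O[C@H](c1ccc(O)c(O)c1)[C@@H](O)C2 | starting material
9 | 5,7,3',4'-tetra-O-benzyl-(+)-catechin (2R,3S) | c5ccccc5COc1cc(OCc5ccccc5)c2c(c1)O[C@H](c1ccc(OCc5ccccc5)c(OCc5ccccc5)c1)[C@@H](O)C2 | intermediate
10 | 3,5,7,3',4'-penta-O-benzyl-(+)-catechin (2R,3S) | c5ccccc5COc1cc(OCc5ccccc5)c2c(c1)O[C@H](c1ccc(OCc5ccccc5)c(OCc5ccccc5)c1)[C@@H](OCc5ccccc5)C2 | intermediate
11 | D-6-carbaldehyde: 8-bromo-6-formyl-5,7,3',4'-tetra-O-benzyl-3-O-TBS-epicatechin-(4β→8)-(penta-O-benzylcatechin) | O=Cc2c(OCc5ccccc5)c(Br)c3c(c2OCc5ccccc5)[C@H](c2c(OCc5ccccc5)cc(OCc5ccccc5)c4c2O[C@H](c2ccc(OCc5ccccc5)c(OCc5ccccc5)c2)[C@@H](OCc5ccccc5)C4)[C@@H](O[Si](C)(C)C(C)(C)C)[C@@H](c2ccc(OCc5ccccc5)c(OCc5ccccc5)c2)O3 | intermediate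
12 | 6-ethynyl dimer (formyl of 11 replaced by ethynyl) | C#Cc2c(OCc5ccccc5)c(Br)c3c(c2OCc5ccccc5)[C@H](c2c(OCc5ccccc5)cc(OCc5ccccc5)c4c2O[C@H](c2ccc(OCc5ccccc5)c(OCc5ccccc5)c2)[C@@H](OCc5ccccc5)C4)[C@@H](O[Si](C)(C)C(C)(C)C)[C@@H](c2ccc(OCc5ccccc5)c(OCc5ccccc5)c2)O3 | intermediate
13 | 6-[1-(4,4,5,5-tetramethyl-1,3,2-dioxaborolan-2-yl)vinyl] dimer | C=C(B1OC(C)(C)C(C)(C)O1)c2c(OCc5ccccc5)c(Br)c3c(c2OCc5ccccc5)[C@H](c2c(OCc5ccccc5)cc(OCc5ccccc5)c4c2O[C@H](c2ccc(OCc5ccccc5)c(OCc5ccccc5)c2)[C@@H](OCc5ccccc5)C4)[C@@H](O[Si](C)(C)C(C)(C)C)[C@@H](c2ccc(OCc5ccccc5)c(OCc5ccccc5)c2)O3 | intermediate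
14 | 3,5-bis(benzyloxy)benzaldehyde | O=Cc1cc(OCc5ccccc5)cc(OCc5ccccc5)c1 | starting material
15 | 2-iodo-3,5-bis(benzyloxy)benzaldehyde | O=Cc1cc(OCc5ccccc5)cc(OCc5ccccc5)c1I | intermediate
16 | 2-[1-(D-6-yl)vinyl]-3,5-bis(benzyloxy)benzaldehyde | O=Cc1cc(OCc5ccccc5)cc(OCc5ccccc5)c1C(=C)c2c(OCc5ccccc5)c(Br)c3c(c2OCc5ccccc5)[C@H](c2c(OCc5ccccc5)cc(OCc5ccccc5)c4c2O[C@H](c2ccc(OCc5ccccc5)c(OCc5ccccc5)c2)[C@@H](OCc5ccccc5)C4)[C@@H](O[Si](C)(C)C(C)(C)C)[C@@H](c2ccc(OCc5ccccc5)c(OCc5ccccc5)c2)O3 | intermediate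
17 | (3R)-4,6-bis(benzyloxy)-3-(D-6-yl)indan-1-one | O=C1C[C@@H](c2c(OCc5ccccc5)c(Br)c3c(c2OCc5ccccc5)[C@H](c2c(OCc5ccccc5)cc(OCc5ccccc5)c4c2O[C@H](c2ccc(OCc5ccccc5)c(OCc5ccccc5)c2)[C@@H](OCc5ccccc5)C4)[C@@H](O[Si](C)(C)C(C)(C)C)[C@@H](c2ccc(OCc5ccccc5)c(OCc5ccccc5)c2)O3)c2c(OCc5ccccc5)cc(OCc5ccccc5)cc12 | intermediate
18 | Criegee adduct: 1-hydroxy-1-(3-chlorobenzoylperoxy) derivative of 17 (C1 unassigned, not isolated) | OC1(OOC(=O)c6cccc(Cl)c6)C[C@@H](c2c(OCc5ccccc5)c(Br)c3c(c2OCc5ccccc5)[C@H](c2c(OCc5ccccc5)cc(OCc5ccccc5)c4c2O[C@H](c2ccc(OCc5ccccc5)c(OCc5ccccc5)c2)[C@@H](OCc5ccccc5)C4)[C@@H](O[Si](C)(C)C(C)(C)C)[C@@H](c2ccc(OCc5ccccc5)c(OCc5ccccc5)c2)O3)c2c(OCc5ccccc5)cc(OCc5ccccc5)cc12 | intermediate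
19 | (4R)-5,7-bis(benzyloxy)-4-(D-6-yl)-3,4-dihydrocoumarin (unit T with C2 as lactone carbonyl) | O=C1C[C@@H](c2c(OCc5ccccc5)c(Br)c3c(c2OCc5ccccc5)[C@H](c2c(OCc5ccccc5)cc(OCc5ccccc5)c4c2O[C@H](c2ccc(OCc5ccccc5)c(OCc5ccccc5)c2)[C@@H](OCc5ccccc5)C4)[C@@H](O[Si](C)(C)C(C)(C)C)[C@@H](c2ccc(OCc5ccccc5)c(OCc5ccccc5)c2)O3)c2c(OCc5ccccc5)cc(OCc5ccccc5)cc2O1 | intermediate
20 | potassium enolate of 19 (not isolated) | [K+].[O-]C1=C[C@@H](c2c(OCc5ccccc5)c(Br)c3c(c2OCc5ccccc5)[C@H](c2c(OCc5ccccc5)cc(OCc5ccccc5)c4c2O[C@H](c2ccc(OCc5ccccc5)c(OCc5ccccc5)c2)[C@@H](OCc5ccccc5)C4)[C@@H](O[Si](C)(C)C(C)(C)C)[C@@H](c2ccc(OCc5ccccc5)c(OCc5ccccc5)c2)O3)c2c(OCc5ccccc5)cc(OCc5ccccc5)cc2O1 | intermediate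
21 | (3R,4R)-3-hydroxy-5,7-bis(benzyloxy)-4-(D-6-yl)-3,4-dihydrocoumarin (3,4-trans) | O=C1[C@H](O)[C@@H](c2c(OCc5ccccc5)c(Br)c3c(c2OCc5ccccc5)[C@H](c2c(OCc5ccccc5)cc(OCc5ccccc5)c4c2O[C@H](c2ccc(OCc5ccccc5)c(OCc5ccccc5)c2)[C@@H](OCc5ccccc5)C4)[C@@H](O[Si](C)(C)C(C)(C)C)[C@@H](c2ccc(OCc5ccccc5)c(OCc5ccccc5)c2)O3)c2c(OCc5ccccc5)cc(OCc5ccccc5)cc2O1 | intermediate
22 | (3R,4R)-3-(TBS-oxy)-5,7-bis(benzyloxy)-4-(D-6-yl)-3,4-dihydrocoumarin | O=C1[C@H](O[Si](C)(C)C(C)(C)C)[C@@H](c2c(OCc5ccccc5)c(Br)c3c(c2OCc5ccccc5)[C@H](c2c(OCc5ccccc5)cc(OCc5ccccc5)c4c2O[C@H](c2ccc(OCc5ccccc5)c(OCc5ccccc5)c2)[C@@H](OCc5ccccc5)C4)[C@@H](O[Si](C)(C)C(C)(C)C)[C@@H](c2ccc(OCc5ccccc5)c(OCc5ccccc5)c2)O3)c2c(OCc5ccccc5)cc(OCc5ccccc5)cc2O1 | intermediate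
23 | 4-bromo-1,2-bis(benzyloxy)benzene | Brc1ccc(OCc5ccccc5)c(OCc5ccccc5)c1 | starting material
24 | 3,4-bis(benzyloxy)phenyllithium (not isolated) | [Li]c1ccc(OCc5ccccc5)c(OCc5ccccc5)c1 | intermediate
25 | 3,4-bis(benzyloxy)phenylcerium dichloride (not isolated) | Cl[Ce](Cl)c1ccc(OCc5ccccc5)c(OCc5ccccc5)c1 | intermediate
26 | lactol: 2-hydroxy-2-[3,4-bis(benzyloxy)phenyl]-3-(TBS-oxy)-5,7-bis(benzyloxy)-4-(D-6-yl)chroman (3,4-trans, C2 unassigned) | CC(C)(C)[Si](C)(C)O[C@@H]1[C@@H](c2c(OCc5ccccc5)c(Br)c3c(c2OCc5ccccc5)[C@H](c2c(OCc5ccccc5)cc(OCc5ccccc5)c4c2O[C@H](c2ccc(OCc5ccccc5)c(OCc5ccccc5)c2)[C@@H](OCc5ccccc5)C4)[C@@H](O[Si](C)(C)C(C)(C)C)[C@@H](c2ccc(OCc5ccccc5)c(OCc5ccccc5)c2)O3)c2c(OCc5ccccc5)cc(OCc5ccccc5)cc2OC1(O)c1ccc(OCc5ccccc5)c(OCc5ccccc5)c1 | intermediate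
27 | bis-silyl trimer | CC(C)(C)[Si](C)(C)O[C@@H]1[C@@H](c2c(OCc5ccccc5)c(Br)c3c(c2OCc5ccccc5)[C@H](c2c(OCc5ccccc5)cc(OCc5ccccc5)c4c2O[C@H](c2ccc(OCc5ccccc5)c(OCc5ccccc5)c2)[C@@H](OCc5ccccc5)C4)[C@@H](O[Si](C)(C)C(C)(C)C)[C@@H](c2ccc(OCc5ccccc5)c(OCc5ccccc5)c2)O3)c2c(OCc5ccccc5)cc(OCc5ccccc5)cc2O[C@@H]1c1ccc(OCc5ccccc5)c(OCc5ccccc5)c1 | intermediate
28 | diol: the trimer of 27 with free 3-OH on units T and M | O[C@@H]1[C@@H](c2c(OCc5ccccc5)c(Br)c3c(c2OCc5ccccc5)[C@H](c2c(OCc5ccccc5)cc(OCc5ccccc5)c4c2O[C@H](c2ccc(OCc5ccccc5)c(OCc5ccccc5)c2)[C@@H](OCc5ccccc5)C4)[C@@H](O)[C@@H](c2ccc(OCc5ccccc5)c(OCc5ccccc5)c2)O3)c2c(OCc5ccccc5)cc(OCc5ccccc5)cc2O[C@@H]1c1ccc(OCc5ccccc5)c(OCc5ccccc5)c1 | intermediate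
29 | 3,4,5-tris(benzyloxy)benzoic acid | OC(=O)c1cc(OCc5ccccc5)c(OCc5ccccc5)c(OCc5ccccc5)c1 | starting material
30 | fully benzylated 8-bromo trimer bis(3,4,5-tri-O-benzylgallate) on O3 of units T and M | O=C(O[C@@H]1[C@@H](c2c(OCc5ccccc5)c(Br)c3c(c2OCc5ccccc5)[C@H](c2c(OCc5ccccc5)cc(OCc5ccccc5)c4c2O[C@H](c2ccc(OCc5ccccc5)c(OCc5ccccc5)c2)[C@@H](OCc5ccccc5)C4)[C@@H](OC(=O)c2cc(OCc5ccccc5)c(OCc5ccccc5)c(OCc5ccccc5)c2)[C@@H](c2ccc(OCc5ccccc5)c(OCc5ccccc5)c2)O3)c2c(OCc5ccccc5)cc(OCc5ccccc5)cc2O[C@@H]1c1ccc(OCc5ccccc5)c(OCc5ccccc5)c1)c1cc(OCc5ccccc5)c(OCc5ccccc5)c(OCc5ccccc5)c1 | intermediate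
31 | CNP0112921.1 | O=C(O[C@@H]1[C@@H](c2c(O)cc3c(c2O)[C@H](c2c(O)cc(O)c4c2O[C@H](c2ccc(O)c(O)c2)[C@@H](O)C4)[C@@H](OC(=O)c2cc(O)c(O)c(O)c2)[C@@H](c2ccc(O)c(O)c2)O3)c2c(O)cc(O)cc2O[C@@H]1c1ccc(O)c(O)c1)c1cc(O)c(O)c(O)c1 | target

## Step count and risk

Total: 21 steps. Longest linear sequence: 18 steps (steps 1–5, 8–10 and 12–21 from (−)-epicatechin).

**Step 14 (key step).** Two things are most likely to go wrong. The peracid may hydroxylate the benzyloxyarenes, above all ring A of the catechin unit with its free C6 position. The methylene group may migrate in place of the aryl carbon, since both benzyloxy groups are meta to the migrating carbon and give it no help. The fallback drops the ketone and builds the lactone by annulation. It sets out from aldehyde 11: Knoevenagel condensation with Meldrum's acid should give the arylidene Meldrum's acid F1. Heating F1 with 3,5-bis(benzyloxy)phenol in pyridine should give conjugate C-alkylation ortho to the phenol, lactonisation and decarboxylation, leading to lactone 19 together with its C4 epimer F2, to be separated. The route is rejoined at 19; ligand control of C4 is lost.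

**Step 5.** Hydride abstraction at C4 may be slow or incomplete because ring A now carries a formyl group and a bromine, and forcing it invites over-oxidation. The fallback takes the formyl group out before the oxidation. It sets out from 6: Ohira–Bestmann homologation should give the monomeric alkyne F3; DDQ with 2-ethoxyethanol should give the C4 ether F4; TMSOTf coupling of F4 with 10 returns to the route at alkyne 12.

**Step 10.** The copper–boron addition may place boron on the terminal carbon, because the alkyne is electron-rich and flanked by two benzyloxy groups. The fallback reaches the same boronate through a ketone. It sets out from 12: Ph3PAuNTf2-catalysed Markovnikov hydration should give the methyl ketone F5; KN(SiMe3)2 and PhNTf2 should give the enol triflate F6; Miyaura borylation of F6 (B2pin2, PdCl2(PPh3)2, PPh3, KOPh) returns to the route at 13.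

**Step 13.** Insertion of the tetra-ortho-substituted 1,1-diarylethene into the Rh–H bond may be slow, so that decarbonylation of the acyl rhodium species or poor facial discrimination takes over. The fallback makes the indanone by a different ring closure. 1-[3,5-Bis(benzyloxy)phenyl]ethanone is brominated with NBS to the bromo ketone F7. Starting from aldehyde 11, Claisen–Schmidt condensation with F7 should give the chalcone F8, and an asymmetric reductive Heck cyclisation of F8 (Pd(OAc)2, (R)-3,5-Xyl-MeO-BIPHEP, 1,8-bis(dimethylamino)naphthalene, DMF) returns to the route at indanone 17.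

**Step 18.** Hydride delivery may lack facial selectivity, because the pseudo-axial C4 aryl group shields the face that must be attacked; proton loss from C3 of the oxocarbenium ion could also erode C3. The fallback sets C2 in an open-chain reduction and closes the ring by substitution. It sets out from hydroxy lactone 21: an excess of 25 should give the dihydroxy ketone F9 (ring-opened form shown). Chelation-controlled reduction with Zn(BH4)2 should give the anti (2S,3R) triol F10. Mitsunobu closure (PPh3, DIAD) by the phenol onto the benzylic carbinol with inversion should give the flavan F11 with free O3 on unit T, and fluoride desilylation of F11 returns to the route at diol 28. Partial ionisation at the electron-rich benzylic centre during the Mitsunobu step is the residual risk of this detour.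

## Further compounds

F1 | step 14 | arylidene Meldrum's acid of aldehyde 11 (5-(D-6-ylmethylene)-2,2-dimethyl-1,3-dioxane-4,6-dione) | CC1(C)OC(=O)C(=Cc2c(OCc5ccccc5)c(Br)c3c(c2OCc5ccccc5)[C@H](c2c(OCc5ccccc5)cc(OCc5ccccc5)c4c2O[C@H](c2ccc(OCc5ccccc5)c(OCc5ccccc5)c2)[C@@H](OCc5ccccc5)C4)[C@@H](O[Si](C)(C)C(C)(C)C)[C@@H](c2ccc(OCc5ccccc5)c(OCc5ccccc5)c2)O3)C(=O)O1
F2 | step 14 | C4 epimer of lactone 19 | O=C1C[C@H](c2c(OCc5ccccc5)c(Br)c3c(c2OCc5ccccc5)[C@H](c2c(OCc5ccccc5)cc(OCc5ccccc5)c4c2O[C@H](c2ccc(OCc5ccccc5)c(OCc5ccccc5)c2)[C@@H](OCc5ccccc5)C4)[C@@H](O[Si](C)(C)C(C)(C)C)[C@@H](c2ccc(OCc5ccccc5)c(OCc5ccccc5)c2)O3)c2c(OCc5ccccc5)cc(OCc5ccccc5)cc2O1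
F3 | step 5 | 8-bromo-6-ethynyl-5,7,3',4'-tetra-O-benzyl-3-O-TBS-(−)-epicatechin | CC(C)(C)[Si](C)(C)O[C@@H]1Cc2c(OCc5ccccc5)c(C#C)c(OCc5ccccc5)c(Br)c2O[C@@H]1c1ccc(OCc5ccccc5)c(OCc5ccccc5)c1
F4 | step 5 | 4β-(2-ethoxyethoxy)-8-bromo-6-ethynyl-5,7,3',4'-tetra-O-benzyl-3-O-TBS-epicatechin | CC(C)(C)[Si](C)(C)O[C@@H]1[C@@H](OCCOCC)c2c(OCc5ccccc5)c(C#C)c(OCc5ccccc5)c(Br)c2O[C@@H]1c1ccc(OCc5ccccc5)c(OCc5ccccc5)c1
F5 | step 10 | 6-acetyl dimer (D-6-yl methyl ketone) | CC(=O)c2c(OCc5ccccc5)c(Br)c3c(c2OCc5ccccc5)[C@H](c2c(OCc5ccccc5)cc(OCc5ccccc5)c4c2O[C@H](c2ccc(OCc5ccccc5)c(OCc5ccccc5)c2)[C@@H](OCc5ccccc5)C4)[C@@H](O[Si](C)(C)C(C)(C)C)[C@@H](c2ccc(OCc5ccccc5)c(OCc5ccccc5)c2)O3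
F6 | step 10 | 1-(D-6-yl)vinyl triflate | C=C(OS(=O)(=O)C(F)(F)F)c2c(OCc5ccccc5)c(Br)c3c(c2OCc5ccccc5)[C@H](c2c(OCc5ccccc5)cc(OCc5ccccc5)c4c2O[C@H](c2ccc(OCc5ccccc5)c(OCc5ccccc5)c2)[C@@H](OCc5ccccc5)C4)[C@@H](O[Si](C)(C)C(C)(C)C)[C@@H](c2ccc(OCc5ccccc5)c(OCc5ccccc5)c2)O3
F7 | step 13 | 1-[2-bromo-3,5-bis(benzyloxy)phenyl]ethanone | CC(=O)c1cc(OCc5ccccc5)cc(OCc5ccccc5)c1Br
F8 | step 13 | (E)-1-[2-bromo-3,5-bis(benzyloxy)phenyl]-3-(D-6-yl)prop-2-en-1-one | O=C(/C=C/c2c(OCc5ccccc5)c(Br)c3c(c2OCc5ccccc5)[C@H](c2c(OCc5ccccc5)cc(OCc5ccccc5)c4c2O[C@H](c2ccc(OCc5ccccc5)c(OCc5ccccc5)c2)[C@@H](OCc5ccccc5)C4)[C@@H](O[Si](C)(C)C(C)(C)C)[C@@H](c2ccc(OCc5ccccc5)c(OCc5ccccc5)c2)O3)c1cc(OCc5ccccc5)cc(OCc5ccccc5)c1Br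
F9 | step 18 | (2R,3R)-1-[3,4-bis(benzyloxy)phenyl]-2-hydroxy-3-[2-hydroxy-4,6-bis(benzyloxy)phenyl]-3-(D-6-yl)propan-1-one | O=C(c1ccc(OCc5ccccc5)c(OCc5ccccc5)c1)[C@H](O)[C@@H](c2c(OCc5ccccc5)c(Br)c3c(c2OCc5ccccc5)[C@H](c2c(OCc5ccccc5)cc(OCc5ccccc5)c4c2O[C@H](c2ccc(OCc5ccccc5)c(OCc5ccccc5)c2)[C@@H](OCc5ccccc5)C4)[C@@H](O[Si](C)(C)C(C)(C)C)[C@@H](c2ccc(OCc5ccccc5)c(OCc5ccccc5)c2)O3)c2c(OCc5ccccc5)cc(OCc5ccccc5)cc2O
F10 | step 18 | anti triol: 1-[3,4-bis(benzyloxy)phenyl]-3-[2-hydroxy-4,6-bis(benzyloxy)phenyl]-3-(D-6-yl)propane-1,2-diol (carbinol carbons 2S,3R in flavan numbering) | O[C@@H](c1ccc(OCc5ccccc5)c(OCc5ccccc5)c1)[C@H](O)[C@@H](c2c(OCc5ccccc5)c(Br)c3c(c2OCc5ccccc5)[C@H](c2c(OCc5ccccc5)cc(OCc5ccccc5)c4c2O[C@H](c2ccc(OCc5ccccc5)c(OCc5ccccc5)c2)[C@@H](OCc5ccccc5)C4)[C@@H](O[Si](C)(C)C(C)(C)C)[C@@H](c2ccc(OCc5ccccc5)c(OCc5ccccc5)c2)O3)c2c(OCc5ccccc5)cc(OCc5ccccc5)cc2O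
F11 | step 18 | trimer of 27 with free 3-OH on unit T and 3-O-TBS on unit M | O[C@@H]1[C@@H](c2c(OCc5ccccc5)c(Br)c3c(c2OCc5ccccc5)[C@H](c2c(OCc5ccccc5)cc(OCc5ccccc5)c4c2O[C@H](c2ccc(OCc5ccccc5)c(OCc5ccccc5)c2)[C@@H](OCc5ccccc5)C4)[C@@H](O[Si](C)(C)C(C)(C)C)[C@@H](c2ccc(OCc5ccccc5)c(OCc5ccccc5)c2)O3)c2c(OCc5ccccc5)cc(OCc5ccccc5)cc2O[C@@H]1c1ccc(OCc5ccccc5)c(OCc5ccccc5)c1
A1 | alternative 1 | 2-(5,7,3',4'-tetra-O-benzyl-3-O-TBS-epicatechin-4β-yl)-3-benzyloxycyclobut-2-en-1-one | CC(C)(C)[Si](C)(C)O[C@@H]1[C@@H](C2=C(OCc5ccccc5)CC2=O)c2c(OCc5ccccc5)cc(OCc5ccccc5)cc2O[C@@H]1c1ccc(OCc5ccccc5)c(OCc5ccccc5)c1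
A2 | alternative 1 | 3,3-diethoxy-1-(triisopropylsilyloxy)propyne | CCOC(OCC)C#CO[Si](C(C)C)(C(C)C)C(C)C
A3 | alternative 1 | unit T flavan carrying the new arene (C8a OH, C4a diethyl acetal, C5 OTIPS, C7 OBn, C8 H) | CC(C)(C)[Si](C)(C)O[C@@H]1[C@@H](c2c(OCc5ccccc5)cc(O)c(C(OCC)OCC)c2O[Si](C(C)C)(C(C)C)C(C)C)c2c(OCc5ccccc5)cc(OCc5ccccc5)cc2O[C@@H]1c1ccc(OCc5ccccc5)c(OCc5ccccc5)c1
A4 | alternative 2 | trans-epoxide: aryl ether of unit T gallate whose O1–C2(aryl)–C3/C4 oxirane carries penta-O-benzylcatechin-8-yl at C4 | O=C(O[C@@H]1[C@@H](c2c(OCc5ccccc5)cc(O[C@H](c3ccc(OCc5ccccc5)c(OCc5ccccc5)c3)[C@@H]3O[C@H]3c4c(OCc5ccccc5)cc(OCc5ccccc5)c6c4O[C@H](c4ccc(OCc5ccccc5)c(OCc5ccccc5)c4)[C@@H](OCc5ccccc5)C6)cc2OCc5ccccc5)c2c(OCc5ccccc5)cc(OCc5ccccc5)cc2O[C@@H]1c1ccc(OCc5ccccc5)c(OCc5ccccc5)c1)c1cc(OCc5ccccc5)c(OCc5ccccc5)c(OCc5ccccc5)c1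
A5 | alternative 2 | benzylated trimer with free 3-hydroxyl on unit M and gallate on unit T | O=C(O[C@@H]1[C@@H](c2c(OCc5ccccc5)cc3c(c2OCc5ccccc5)[C@H](c2c(OCc5ccccc5)cc(OCc5ccccc5)c4c2O[C@H](c2ccc(OCc5ccccc5)c(OCc5ccccc5)c2)[C@@H](OCc5ccccc5)C4)[C@@H](O)[C@@H](c2ccc(OCc5ccccc5)c(OCc5ccccc5)c2)O3)c2c(OCc5ccccc5)cc(OCc5ccccc5)cc2O[C@@H]1c1ccc(OCc5ccccc5)c(OCc5ccccc5)c1)c1cc(OCc5ccccc5)c(OCc5ccccc5)c(OCc5ccccc5)c1
A6 | alternative 3 | bis-aryl carbinol bearing the enol gallate (carbinol centre and alkene geometry unassigned) | OC(c2c(OCc5ccccc5)c(Br)c3c(c2OCc5ccccc5)[C@H](c2c(OCc5ccccc5)cc(OCc5ccccc5)c4c2O[C@H](c2ccc(OCc5ccccc5)c(OCc5ccccc5)c2)[C@@H](OCc5ccccc5)C4)[C@@H](O[Si](C)(C)C(C)(C)C)[C@@H](c2ccc(OCc5ccccc5)c(OCc5ccccc5)c2)O3)c2c(OCc5ccccc5)cc(OCc5ccccc5)cc2OC(c1ccc(OCc5ccccc5)c(OCc5ccccc5)c1)=COC(=O)c1cc(OCc5ccccc5)c(OCc5ccccc5)c(OCc5ccccc5)c1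
A7 | alternative 3 | benzylated trimer with gallate on unit T, silyl ether on unit M and bromine at C8 of unit M | O=C(O[C@@H]1[C@@H](c2c(OCc5ccccc5)c(Br)c3c(c2OCc5ccccc5)[C@H](c2c(OCc5ccccc5)cc(OCc5ccccc5)c4c2O[C@H](c2ccc(OCc5ccccc5)c(OCc5ccccc5)c2)[C@@H](OCc5ccccc5)C4)[C@@H](O[Si](C)(C)C(C)(C)C)[C@@H](c2ccc(OCc5ccccc5)c(OCc5ccccc5)c2)O3)c2c(OCc5ccccc5)cc(OCc5ccccc5)cc2O[C@@H]1c1ccc(OCc5ccccc5)c(OCc5ccccc5)c1)c1cc(OCc5ccccc5)c(OCc5ccccc5)c(OCc5ccccc5)c1
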